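Ines and Tomas have two earlier runs, south and west, and must say what three new flasks hold after 25 h. The new flasks differ in temperature.

| flask | starting material | protic impurity | temperature | remark | time |
|---|---|---|---|---|---|
| south | 0.067 M | 0.050 M | 72 °C | run made earlier |  |
| west | 0.15 M | 0.050 M | 89 °C | run made earlier |  |
| blue | 0.10 M | 0.0500 M | 80 °C |  | 25 h |
| amber | 0.10 M | 0.0500 M | 95 °C |  | 25 h |
| ochre | 0.10 M | 0.0500 M | 65 °C |  | 25 h |

- south (time / h: product / %, starting material / %): 1.33: 0.2, 99.4; 4.00: 0, 97.6; 8.00: 0.4, 93.9; 10.0: 0.7, 93.3; 15.0: 1.4, 90.5; 20.0: 0.7, 88.0
- west (time / h: product / %, starting material / %): 0.833: 0, 98.2; 2.50: 0.2, 92.5; 5.00: 1.8, 85.5; 6.00: 3.1, 83.1; 10.0: 8.1, 72.5; 12.0: 13.3, 67.6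

(each reading ± 0.5 percentage points)

* the flask with the highest amount of product, in percent of the starting material charged ("all alike" if they lie within 1.5 percentage points) (blue / amber / ochre / all alike)
* final product, as a percentage of the starting material charged, in blue
* final product, as a percentage of the starting material charged, in amber
* final product, as a percentage of the starting material charged, in ochre



Tomas divides the product gained between two readings by the starting material lost between them, so that time drops out. He calls this the product share. In west, the share from 0.833 h to 5.00 h reads 0.142. From 10.0 h to 12.0 h, the late product share reads 1.06, but that is a reading: each of the four numbers carries 0.5 percentage points and the differences are small, so the share may well lie below one.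

Ines takes the late share as near one, and her forecast says “nearly everything consumed appears as product”. It names amber as the highest, with 6% in blue, 45% in amber and 0.4% in ochre, taking 74% of the charge as consumed in amber. That 45% is also what a straight line through the last two readings of west gives at the time asked.

Tomas disputes the consumption. To him, a share that climbs suggests product helping to make product (autocatalysis), so the decay in amber need not stay steady. West had lost 0.0287 M by its last reading. Taking the same loss for amber gives a rough ceiling of 71.3%, and he commits to a figure between 45% and that estimate.

The flasks give 5.05% in blue, 56.3% in amber and 0.400% in ochre, with amber highest.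

    starting material + product → 2 product (k = 2.68 × 10⁻⁴ M⁻¹ s⁻¹, Ea = 87.0 kJ mol⁻¹)
    starting material → product (k = 1.98 × 10⁻⁷ s⁻¹, Ea = 118 kJ mol⁻¹)
    starting material + protic impurity → quenched substrate (k = 7.70 × 10⁻⁵ M⁻¹ s⁻¹, Ea = 98.0 kJ mol⁻¹)
    (constants at 80 °C)

Amber's 56.3% falls inside Tomas's range, and the forecast is 11 points low. Between 12.5 h and 25.0 h, amber's product share, the same quantity as west's late 1.06, is 0.873, and with the product-fed step struck out amber ends at 6.18%. What amber's product falls short of the charge is mainly due to the passing of starting material and protic impurity into quenched substrate: without that step amber gives 97.5%. Ines's steady decay comes near in the cooler flasks: ochre used 7.43% of its charge against her 8%, and blue 27.4% against her 30%. Over those same hours, blue's share stands at 0.290.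

The earlier runs and the new flask are calculated from invented constants; noise was put on by code.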